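The cyclohexene ring (C1 = quaternary epoxide carbon bearing C7H2OBz, C2–OAc, C3–OBz, C4=C5, C6 = epoxide CH) is opened at its only olefin, C4=C5, the retron of ring-closing metathesis. One operation closes the carbocycle from an acyclic, sugar-derived 1,7-diene. L-Sorbose C1–C5 supply C7, C1, C2, C3 and C4: its C3/C4 stereocentres become C2/C3, and C5 is sacrificed to a vinyl group by zinc fragmentation. Allyl bromide supplies C6 and C5. The precursor carries C1 as a tertiary carbinol in place of the epoxide. After closure, dehydration (both C1 epimers converge) and anti-selective epoxidation install the oxirane.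

Key step: step 5

Remark: target numbering C1–C7 as defined above is used for all intermediates; compound 1 is taken as a catalogue sugar (otherwise one step from diacetone-L-sorbose by partial hydrolysis).

Step 1
Reactants: 1 monoacetone-L-sorbose (2,3-O-isopropylidene-α-L-sorbofuranose)
Product: 2 iodide (6-deoxy-6-iodo-2,3-O-isopropylidene-α-L-sorbofuranose)
Conditions: I2, PPh3, imidazole, THF, 0 °C → rt
Reagents that add atoms: iodine, II
Why: Garegg–Samuelsson (Appel-type) iodination, in which only the unhindered primary C6 oxyphosphonium is displaced by iodide, the neopentyl-type O1 hydroxymethyl on the ketal carbon and the secondary O4–H being inert to SN2; no stereocentre is touched.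

Step 2
Reactants: 2 iodide (6-deoxy-6-iodo-2,3-O-isopropylidene-α-L-sorbofuranose)
Product: 3 iodo dibenzoate (1,4-di-O-benzoyl-6-deoxy-6-iodo-2,3-O-isopropylidene-α-L-sorbofuranose)
Conditions: BzCl, pyridine, DMAP (cat.), CH2Cl2, 0 °C → rt
Reagents that add atoms: benzoyl chloride, O=C(Cl)c1ccccc1
Why: Acylation of both remaining hydroxyls places benzoates on the oxygens that end as O7 and O3 of the target, while the anomeric acetonide keeps the future acetate oxygen (O2) masked; no stereocentre is affected.

Step 3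
Reactants: 3 iodo dibenzoate (1,4-di-O-benzoyl-6-deoxy-6-iodo-2,3-O-isopropylidene-α-L-sorbofuranose); 4 allyl bromide
Product: 6 diene diol (3R,4S,5R)-5-(benzoyloxymethyl)-4,5-dihydroxyocta-1,7-dien-3-yl benzoate, via hydroxy ketone 5 (not isolated)
Conditions: Zn dust (activated), THF/H2O 4:1, sonication, 40 °C
Reagents that add atoms: none
Why: Bernet–Vasella-type zinc fragmentation (C–I insertion, β-elimination of the ring oxygen to the vinyl group, collapse of the anomeric ketal with loss of acetone) unmasks α-hydroxy ketone 5, which is trapped at once by aqueous Barbier allylation; zinc chelation between carbonyl and free α-hydroxyl (Cram chelate) should favour the drawn C1 configuration, which is erased in step 6 in any case, and the sugar stereocentres (target C2, C3) are untouched.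

Step 4
Reactants: 6 diene diol (3R,4S,5R)-5-(benzoyloxymethyl)-4,5-dihydroxyocta-1,7-dien-3-yl benzoate
Product: 7 diene acetate (3R,4S,5R)-4-acetoxy-5-(benzoyloxymethyl)-5-hydroxyocta-1,7-dien-3-yl benzoate
Conditions: Ac2O, pyridine, DMAP (cat.), CH2Cl2, 0 °C
Reagents that add atoms: acetic anhydride, CC(=O)OC(C)=O
Why: Selective O-acetylation of the secondary C2 hydroxyl by nucleophilic catalysis, the tertiary C1 hydroxyl being unreactive under these conditions; no stereocentre is affected.

Step 5
Reactants: 7 diene acetate (3R,4S,5R)-4-acetoxy-5-(benzoyloxymethyl)-5-hydroxyocta-1,7-dien-3-yl benzoate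
Product: 8 cyclohexenol (1R,5R,6S)-6-acetoxy-5-benzoyloxy-1-(benzoyloxymethyl)cyclohex-3-en-1-ol
Conditions: Grubbs II (5 mol%), CH2Cl2 (5 mM), 40 °C
Reagents that add atoms: none
Why: Ring-closing olefin metathesis (Chauvin mechanism): the ruthenium alkylidene forms at the unhindered allyl terminus (future C5), adds [2+2] across the vinyl group on the benzoate-bearing carbon (future C4) and cycloreverts, expelling ethylene and forming C4=C5. The closest known reaction type is second-generation Grubbs RCM of carbohydrate-derived 1,7-dienes to polyoxygenated cyclohexenes. The ring closed is the six-membered carbocycle, by RCM of a 1,7-diene, the only ring size the two olefins can form. No stereocentre is created; the Z geometry of C4=C5 is imposed by the six-membered ring, and C2/C3 are carried unchanged from L-sorbose. The step needs cyclization to outrun oligomerization and olefin migration, which high dilution, the quaternary C1 (Thorpe–Ingold effect) and the fast-initiating allyl group should secure, while the allylic benzoate and the free tertiary hydroxyl are tolerated. Either C1 epimer cyclizes, so any minor epimer from step 3 is funnelled to the same diene in step 6.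

Step 6
Reactants: 8 cyclohexenol (1R,5R,6S)-6-acetoxy-5-benzoyloxy-1-(benzoyloxymethyl)cyclohex-3-en-1-ol
Product: 9 cyclohexadiene [(5R,6R)-6-acetoxy-5-(benzoyloxy)cyclohexa-1,3-dien-1-yl]methyl benzoate
Conditions: Martin sulfurane, CH2Cl2, 0 °C → rt
Reagents that add atoms: none
Why: Dehydration of the tertiary alcohol through its alkoxysulfonium salt (Martin sulfurane): with the C1–O bond axial only the allylic C6–H is anti-periplanar (C2–H is syn, loss of C7–H would give an enol ester), so elimination should give the conjugated 1,3-diene, removing the C1 stereocentre and merging both C1 epimers.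

Step 7
Reactants: 9 cyclohexadiene [(5R,6R)-6-acetoxy-5-(benzoyloxy)cyclohexa-1,3-dien-1-yl]methyl benzoate
Product: 10 target [(1S,2S,3R,6S)-2-acetoxy-3-(benzoyloxy)-7-oxabicyclo[4.1.0]hept-4-en-1-yl]methyl benzoate
Conditions: mCPBA, NaHCO3, CH2Cl2, 0 °C → rt
Reagents that add atoms: mCPBA (3-chloroperbenzoic acid), OOC(=O)c1cccc(Cl)c1
Why: Prilezhaev epoxidation: the trisubstituted C1=C6 bond is the more nucleophilic olefin of the diene and the peracid should approach anti to the adjacent pseudo-axial C2 acetoxy group, so one syn oxygen transfer sets C1 and C6 (1S,6S) on the face opposite to the acetate, the buffer protecting the vinyl epoxide.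

Compound list
1 | monoacetone-L-sorbose (2,3-O-isopropylidene-α-L-sorbofuranose) | OC[C@]12OC(C)(C)O[C@H]1[C@H](O)[C@H](CO)O2 | starting material
2 | iodide (6-deoxy-6-iodo-2,3-O-isopropylidene-α-L-sorbofuranose) | OC[C@]12OC(C)(C)O[C@H]1[C@H](O)[C@H](CI)O2 | intermediate
3 | iodo dibenzoate (1,4-di-O-benzoyl-6-deoxy-6-iodo-2,3-O-isopropylidene-α-L-sorbofuranose) | O=C(OC[C@]12OC(C)(C)O[C@H]1[C@H](OC(=O)c1ccccc1)[C@H](CI)O2)c1ccccc1 | intermediate
4 | allyl bromide | C=CCBr | starting material
5 | hydroxy ketone (3S,4R)-3-hydroxy-2-oxohex-5-ene-1,4-diyl dibenzoate | O=C(COC(=O)c1ccccc1)[C@@H](O)[C@H](OC(=O)c1ccccc1)C=C | intermediate (not isolated)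
6 | diene diol (3R,4S,5R)-5-(benzoyloxymethyl)-4,5-dihydroxyocta-1,7-dien-3-yl benzoate | C=CC[C@@](O)(COC(=O)c1ccccc1)[C@@H](O)[C@H](OC(=O)c1ccccc1)C=C | intermediate
7 | diene acetate (3R,4S,5R)-4-acetoxy-5-(benzoyloxymethyl)-5-hydroxyocta-1,7-dien-3-yl benzoate | C=CC[C@@](O)(COC(=O)c1ccccc1)[C@@H](OC(C)=O)[C@H](OC(=O)c1ccccc1)C=C | intermediate
8 | cyclohexenol (1R,5R,6S)-6-acetoxy-5-benzoyloxy-1-(benzoyloxymethyl)cyclohex-3-en-1-ol, tertiary OH trans to the C2 acetate | CC(=O)O[C@H]1[C@H](OC(=O)c2ccccc2)C=CC[C@@]1(O)COC(=O)c1ccccc1 | intermediate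
9 | cyclohexadiene [(5R,6R)-6-acetoxy-5-(benzoyloxy)cyclohexa-1,3-dien-1-yl]methyl benzoate | CC(=O)O[C@H]1[C@H](OC(=O)c2ccccc2)C=CC=C1COC(=O)c1ccccc1 | intermediate
10 | [(1S,2S,3R,6S)-2-acetoxy-3-(benzoyloxy)-7-oxabicyclo[4.1.0]hept-4-en-1-yl]methyl benzoate | CC(=O)O[C@H]1[C@H](OC(=O)c2ccccc2)C=C[C@@H]2O[C@@]21COC(=O)c1ccccc1 | target

Total step count: 7. Longest linear sequence: 7 steps (1 → 10).

Steps most likely to fail

Step 7. The peracid may attack the wrong face of C1=C6 (syn to the C2 acetate), the C4=C5 bond or both olefins, or acid may open the vinyl epoxide. The fallback replaces substrate control by hydroxyl-directed, reagent-controlled epoxidation; it sets out from 2 and returns at 10. O1 of 2 is silylated selectively (TBSCl, imidazole, DMF, 0 °C) to silyl ether F1, and benzoylation of O4 gives benzoate F2. The same zinc fragmentation–allylation, through silyloxy ketone F3 (not isolated), gives diene diol F4. Acetylation gives acetate F5, RCM gives cyclohexenol F6, and Martin sulfurane gives silyl diene F7. HF·pyridine liberates dienol F8. Sharpless asymmetric epoxidation (Ti(OiPr)4, L-(+)-diethyl tartrate, TBHP, 4 Å MS, CH2Cl2, −20 °C) can only reach the allylic-alcohol olefin C1=C6; the tartrate-controlled face coincides with the substrate's anti preference, and the product is epoxy alcohol F9. Benzoylation (BzCl, pyridine) then gives 10.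

Step 6. Elimination may run toward C2 or C7 (enol esters), a neighbouring acyloxy group may capture the tertiary cation, or the diene may lose carboxylic acid and aromatize. The fallback is a Peterson olefination, which fixes the position of the new double bond; it sets out from 3 and returns at 9. Ketone 5, generated as in step 3, is trapped with the γ-silylallyl zinc reagent from (E)-(3-bromoprop-1-enyl)trimethylsilane, which reacts at its silicon-bearing carbon to give β-hydroxysilane F10 (C6 epimers, both usable). Acetylation gives silyl acetate F11 and RCM gives cyclic β-hydroxysilane F12. Acid-promoted Peterson elimination (TsOH cat., CH2Cl2, 0 °C) can place the olefin only between C1 and C6, and the ring fixes its geometry, so both epimers should give 9.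

Step 3. The free ketol 5 or its zinc alkoxide may allow benzoyl migration from O3 to O2 or epimerization at C2, or the hindered ketone may be allylated sluggishly. The fallback avoids any free hydroxyl next to the ketone by installing the acetate before ring opening; it sets out from 3 and rejoins the route at 9. Aqueous trifluoroacetic acid (0 °C) removes the acetonide to give hemiketal diol F13 (anomeric mixture), and Ac2O/pyridine/DMAP gives diacetate F14. Zinc fragmentation in the presence of allyl bromide now expels the anomeric acetate and gives acetoxy ketone F15 (not isolated). Its allylation without chelation (Felkin–Anh control) should give mainly tertiary alcohol F16, the C1 epimer of 7. RCM gives cyclohexenol F17. Burgess reagent (syn elimination; C2–H is anti to the hydroxyl in this epimer) then gives 9.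

Further compounds
F1 | step 7 | 1-O-(tert-butyldimethylsilyl)-6-deoxy-6-iodo-2,3-O-isopropylidene-α-L-sorbofuranose | CC(C)(C)[Si](C)(C)OC[C@]12OC(C)(C)O[C@H]1[C@H](O)[C@H](CI)O2
F2 | step 7 | 4-O-benzoyl-1-O-(tert-butyldimethylsilyl)-6-deoxy-6-iodo-2,3-O-isopropylidene-α-L-sorbofuranose | CC(C)(C)[Si](C)(C)OC[C@]12OC(C)(C)O[C@H]1[C@H](OC(=O)c1ccccc1)[C@H](CI)O2
F3 | step 7 | (3S,4R)-1-(tert-butyldimethylsilyloxy)-3-hydroxy-2-oxohex-5-en-4-yl benzoate (not isolated) | O=C(CO[Si](C)(C)C(C)(C)C)[C@@H](O)[C@H](OC(=O)c1ccccc1)C=C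
F4 | step 7 | O7-TBS analogue of diene diol 6 | C=CC[C@@](O)(CO[Si](C)(C)C(C)(C)C)[C@@H](O)[C@H](OC(=O)c1ccccc1)C=C
F5 | step 7 | O7-TBS analogue of diene acetate 7 | C=CC[C@@](O)(CO[Si](C)(C)C(C)(C)C)[C@@H](OC(C)=O)[C@H](OC(=O)c1ccccc1)C=C
F6 | step 7 | O7-TBS analogue of cyclohexenol 8 | CC(=O)O[C@H]1[C@H](OC(=O)c2ccccc2)C=CC[C@@]1(O)CO[Si](C)(C)C(C)(C)C
F7 | step 7 | O7-TBS analogue of cyclohexadiene 9 | CC(=O)O[C@H]1[C@H](OC(=O)c2ccccc2)C=CC=C1CO[Si](C)(C)C(C)(C)C
F8 | step 7 | (1R,6R)-6-acetoxy-2-(hydroxymethyl)cyclohexa-2,4-dien-1-yl benzoate (dienol) | CC(=O)O[C@H]1[C@H](OC(=O)c2ccccc2)C=CC=C1CO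
F9 | step 7 | epoxy alcohol, 10 lacking the C7 benzoate (1S,2S,3R,6S) | CC(=O)O[C@H]1[C@H](OC(=O)c2ccccc2)C=C[C@@H]2O[C@@]21CO
F10 | step 6 | C6-trimethylsilyl analogue of diene diol 6 (β-hydroxysilane, C6 epimers) | C=CC([Si](C)(C)C)[C@@](O)(COC(=O)c1ccccc1)[C@@H](O)[C@H](OC(=O)c1ccccc1)C=C
F11 | step 6 | C6-trimethylsilyl analogue of diene acetate 7 (C6 epimers) | C=CC([Si](C)(C)C)[C@@](O)(COC(=O)c1ccccc1)[C@@H](OC(C)=O)[C@H](OC(=O)c1ccccc1)C=C
F12 | step 6 | C6-trimethylsilyl analogue of cyclohexenol 8 (C6 epimers) | CC(=O)O[C@H]1[C@H](OC(=O)c2ccccc2)C=CC([Si](C)(C)C)[C@@]1(O)COC(=O)c1ccccc1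
F13 | step 3 | 1,4-di-O-benzoyl-6-deoxy-6-iodo-L-sorbofuranose (anomeric mixture) | O=C(OCC1(O)[C@@H](O)[C@H](OC(=O)c2ccccc2)[C@H](CI)O1)c1ccccc1
F14 | step 3 | 2,3-di-O-acetyl-1,4-di-O-benzoyl-6-deoxy-6-iodo-L-sorbofuranose (anomeric mixture) | O=C(OCC1(OC(C)=O)[C@@H](OC(C)=O)[C@H](OC(=O)c2ccccc2)[C@H](CI)O1)c1ccccc1
F15 | step 3 | (3S,4R)-3-acetoxy-2-oxohex-5-ene-1,4-diyl dibenzoate (not isolated) | O=C(COC(=O)c1ccccc1)[C@@H](OC(C)=O)[C@H](OC(=O)c1ccccc1)C=C
F16 | step 3 | C1 epimer of diene acetate 7 (3R,4S,5S) | C=CC[C@](O)(COC(=O)c1ccccc1)[C@@H](OC(C)=O)[C@H](OC(=O)c1ccccc1)C=C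
F17 | step 3 | C1 epimer of cyclohexenol 8 (1S,5R,6S) | CC(=O)O[C@H]1[C@H](OC(=O)c2ccccc2)C=CC[C@]1(O)COC(=O)c1ccccc1
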